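**Plan**

- The target is a 1,4-bis(indol-3-yl)-2,3,5,6-tetramethoxybenzene with no stereocentre, twofold symmetric except that one indole carries 5-OMe and the other 5-OH. The central ring is numbered C1 (bearing the 5-methoxyindolyl), C2, C3, C4 (bearing the 5-hydroxyindolyl), C5, C6.
- Enabling feature: each half (one indole plus C1-C2-C3, or the other indole plus C4-C5-C6) has the carbon skeleton of an indol-3-ylpyruvate, with C1/C4 as the methylene carbon, C2/C5 as the ketone carbon and C3/C6 as the carboxyl carbon.
- Retrosynthesis: cut the one differentiating O-CH3 bond (back to the symmetric bis-5-hydroxy compound, masked as two benzyl ethers), then the four O-CH3 bonds of the central ring (back to the dihydroxybenzoquinone), then the ring bonds C3-C4 and C6-C1, which leaves two identical pyruvate esters.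
- Forward: 5-benzyloxyindole is formylated at C3 and homologated through the azlactone to the pyruvate ester. Two esters are joined head to tail to close the central six-membered ring, the only ring made. Reductive tetra-O-methylation, hydrogenolysis and one O-methylation finish the synthesis.
- Stereochemistry: none to set. The only geometric element, the Z olefin of the azlactone (thermodynamic isomer), disappears on hydrolysis.

Key step: step 5

Remark on the chemistry: 8 and 9 are drawn as keto tautomers although their enols should dominate, and 11 is drawn as one of its equivalent dihydroxyquinone tautomers. All three are handled under argon because their enolates are oxidised easily.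

**Route**

Step 1
Reactants: 1 5-benzyloxyindole
Product: 3 5-benzyloxyindole-3-carboxaldehyde, via iminium chloride 2 (not isolated)
Conditions: POCl3, DMF, 0 to 35 °C; then NaOH aq, 80 °C
Reagents that add atoms: N,N-dimethylformamide CN(C)C=O; water O
Why: Vilsmeier–Haack formylation, in which the chloroiminium ion made from POCl3 and DMF attacks C3 (the most nucleophilic indole carbon) and alkaline hydrolysis of iminium salt 2 should release the aldehyde, the benzyl ether being inert throughout.

Step 2
Reactants: 3 5-benzyloxyindole-3-carboxaldehyde; 4 N-acetylglycine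
Product: 6 (Z)-4-[(1-acetyl-5-benzyloxyindol-3-yl)methylene]-2-methyloxazol-5(4H)-one, via 2-methyloxazol-5(4H)-one 5 (not isolated)
Conditions: Ac2O, NaOAc, 100 °C
Reagents that add atoms: acetic anhydride CC(=O)OC(C)=O
Why: Erlenmeyer–Plöchl azlactone synthesis, in which Ac2O cyclodehydrates 4 to oxazolone 5, whose acidic ring methylene condenses in Perkin fashion with the aldehyde (made more electrophilic by the N-acetylation that the same medium brings about), and the conjugated alkylidene should settle as the thermodynamic Z isomer with the indolyl group cis to the ring nitrogen.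

Step 3
Reactants: 6 (Z)-4-[(1-acetyl-5-benzyloxyindol-3-yl)methylene]-2-methyloxazol-5(4H)-one
Product: 8 3-(5-benzyloxyindol-3-yl)-2-oxopropanoic acid, via acetamidoacrylic acid 7 (not isolated)
Conditions: NaOH aq (2 M), reflux, Ar; then HCl aq, 0 °C
Reagents that add atoms: water O (delivered as hydroxide from sodium hydroxide [Na+].[OH-])
Why: Alkaline azlactone hydrolysis to an arylpyruvic acid, in which hydroxide opens the lactone and removes the labile indole N-acetyl group to give enamide 7 and then hydrolyses the acetamido group through the enamine and imine to the keto acid, while the benzyl ether is stable to base and argon keeps the easily oxidised enolate intact.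

Step 4
Reactants: 8 3-(5-benzyloxyindol-3-yl)-2-oxopropanoic acid
Product: 9 methyl 3-(5-benzyloxyindol-3-yl)-2-oxopropanoate
Conditions: MeI, KHCO3, DMF, 0 °C to rt, Ar
Reagents that add atoms: iodomethane CI
Why: Carboxylate O-alkylation (SN2 esterification), since bicarbonate ionises only the carboxylic acid, which is far more acidic than the enol or the indole N–H, so that iodomethane should give the methyl ester without any acid that would harm the indolylpyruvate.

Step 5
Reactants: 9 methyl 3-(5-benzyloxyindol-3-yl)-2-oxopropanoate (two molecules)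
Product: 11 2,5-bis(5-benzyloxyindol-3-yl)-3,6-dihydroxy-1,4-benzoquinone, via trioxohexanoate 10 (not isolated)
Conditions: KOtBu (1.3 equiv per ester), THF, slow addition of 9 to the base at −20 °C, then 60 °C, Ar; then degassed HCl aq
Reagents that add atoms: none
Why: Proposed new method: adding 9 to the cold base turns every molecule into its potassium enolate before it can meet a neutral ketone, and on warming the enolate carbon (the former methylene) of one molecule attacks the ester carbon of a second with loss of methoxide (intermolecular Claisen acylation, bond C3–C4) to give trioxohexanoate 10, whose central C–H is at once deprotonated by the methoxide set free. The remaining enolate carbon of 10 then attacks the remaining ester carbon in a 6-(enolendo)-exo-trig Dieckmann closure (bond C6–C1), the only ring closure of the step, and the cyclohexane-1,2,4,5-tetraone so formed is a tautomer of the dihydroxyquinone, so that no oxidant is needed and no stereocentre arises. The closest known reaction types are the Claisen and Dieckmann condensations and the alkali-metal-promoted self-condensation of aliphatic 2-oxo esters to 3,6-dialkyl-2,5-dihydroxybenzoquinones, whereas indol-3-ylpyruvate esters, like other arylpyruvates that normally dimerise by aldol addition and lactonisation, have not been taken through it. The selectivity needed is C-acylation at the ester carbon instead of aldol addition to the ketone carbon, and it rests on complete pre-enolisation in an aprotic solvent (no ketone electrophile is left), on K+ held between the enolate oxygen and the ester carbonyl (which activates the ester), on the reversibility of any aldol adduct, and on the irreversible removal of the product as its dianion, a doubly vinylogous carboxylate. The base is kept near 1.3 equiv per ester so that tert-butoxide is used up by the enol and the indole N–H instead of transesterifying the ester, and any N-acylation of an indole anion would be reversed by the methoxide released.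

Step 6
Reactants: 11 2,5-bis(5-benzyloxyindol-3-yl)-3,6-dihydroxy-1,4-benzoquinone
Product: 13 1,4-bis(5-benzyloxyindol-3-yl)-2,3,5,6-tetramethoxybenzene, via leuco tetrol 12 (not isolated)
Conditions: Na2S2O4, THF/H2O, rt, Ar; solvent exchange under Ar; then Me2SO4 (excess), K2CO3, acetone, reflux, Ar
Reagents that add atoms: dimethyl sulfate COS(=O)(=O)OC
Why: Reductive methylation of a quinone, in which dithionite reduces 11 to tetrol 12 and the four phenoxides formed by K2CO3 are capped by Me2SO4 in Williamson fashion, while the far less acidic indole N–H is not ionised by carbonate in acetone and should stay unmethylated.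

Step 7
Reactants: 13 1,4-bis(5-benzyloxyindol-3-yl)-2,3,5,6-tetramethoxybenzene
Product: 14 1,4-bis(5-hydroxyindol-3-yl)-2,3,5,6-tetramethoxybenzene
Conditions: H2 (1 atm), Pd/C (10% palladium on carbon), THF/MeOH, rt
Reagents that add atoms: none
Why: Catalytic hydrogenolysis of benzyl aryl ethers over Pd/C, which should cleave both O–CH2Ph bonds and leave the methyl ethers, the indoles and the hexasubstituted benzene ring untouched.

Step 8
Reactants: 14 1,4-bis(5-hydroxyindol-3-yl)-2,3,5,6-tetramethoxybenzene
Product: 15 3-[4-(5-methoxyindol-3-yl)-2,3,5,6-tetramethoxyphenyl]indol-5-ol (CNP0244913.0)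
Conditions: Me2SO4 (0.8 equiv), K2CO3, acetone, rt, Ar; recovered 14 recycled
Reagents that add atoms: dimethyl sulfate COS(=O)(=O)OC
Why: Williamson O-methylation of a phenoxide with a deficit of electrophile, chosen because the two remote 5-hydroxyl groups are equivalent and react statistically, so that less than one equivalent of Me2SO4 should favour the mono-ether over the di-ether, recovered 14 is recycled, and carbonate again leaves the indole N–H alone.

**Compound list**

1 | 5-benzyloxyindole | c1ccc(COc2ccc3[nH]ccc3c2)cc1 | starting material
2 | [(5-benzyloxy-1H-indol-3-yl)methylene]dimethyliminium chloride | C[N+](C)=Cc1c[nH]c2ccc(OCc3ccccc3)cc12.[Cl-] | intermediate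
3 | 5-benzyloxyindole-3-carboxaldehyde | O=Cc1c[nH]c2ccc(OCc3ccccc3)cc12 | intermediate
4 | N-acetylglycine | CC(=O)NCC(=O)O | starting material
5 | 2-methyloxazol-5(4H)-one | CC1=NCC(=O)O1 | intermediate
6 | (Z)-4-[(1-acetyl-5-benzyloxyindol-3-yl)methylene]-2-methyloxazol-5(4H)-one | CC1=N/C(=C\c2cn(C(C)=O)c3ccc(OCc4ccccc4)cc23)C(=O)O1 | intermediate
7 | (Z)-2-acetamido-3-(5-benzyloxyindol-3-yl)acrylic acid | CC(=O)N/C(=C\c1c[nH]c2ccc(OCc3ccccc3)cc12)C(=O)O | intermediate
8 | 3-(5-benzyloxyindol-3-yl)-2-oxopropanoic acid | O=C(O)C(=O)Cc1c[nH]c2ccc(OCc3ccccc3)cc12 | intermediate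
9 | methyl 3-(5-benzyloxyindol-3-yl)-2-oxopropanoate | COC(=O)C(=O)Cc1c[nH]c2ccc(OCc3ccccc3)cc12 | intermediate
10 | methyl 3,6-bis(5-benzyloxyindol-3-yl)-2,4,5-trioxohexanoate | COC(=O)C(=O)C(c1c[nH]c2ccc(OCc3ccccc3)cc12)C(=O)C(=O)Cc1c[nH]c2ccc(OCc3ccccc3)cc12 | intermediate
11 | 2,5-bis(5-benzyloxyindol-3-yl)-3,6-dihydroxy-1,4-benzoquinone | O=C1C(O)=C(c2c[nH]c3ccc(OCc4ccccc4)cc23)C(=O)C(O)=C1c1c[nH]c2ccc(OCc3ccccc3)cc12 | intermediate
12 | 3,6-bis(5-benzyloxyindol-3-yl)benzene-1,2,4,5-tetrol | Oc1c(O)c(-c2c[nH]c3ccc(OCc4ccccc4)cc23)c(O)c(O)c1-c1c[nH]c2ccc(OCc3ccccc3)cc12 | intermediate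
13 | 1,4-bis(5-benzyloxyindol-3-yl)-2,3,5,6-tetramethoxybenzene | COc1c(OC)c(-c2c[nH]c3ccc(OCc4ccccc4)cc23)c(OC)c(OC)c1-c1c[nH]c2ccc(OCc3ccccc3)cc12 | intermediate
14 | 1,4-bis(5-hydroxyindol-3-yl)-2,3,5,6-tetramethoxybenzene | COc1c(OC)c(-c2c[nH]c3ccc(O)cc23)c(OC)c(OC)c1-c1c[nH]c2ccc(O)cc12 | intermediate
15 | 3-[4-(5-methoxyindol-3-yl)-2,3,5,6-tetramethoxyphenyl]indol-5-ol | COc1ccc2[nH]cc(-c3c(OC)c(OC)c(-c4c[nH]c5ccc(O)cc45)c(OC)c3OC)c2c1 | target

**Summary**

Total step count: 8.
Longest linear sequence: 8 steps (1 to 15; both halves of the central ring come from the same ester 9).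

**Steps most likely to fail**

Step 5 (the step that bears the label "Proposed new method:").
- What may go wrong: wherever proton exchange regenerates the keto form, the enolate may add to the ketone carbonyl, so that aldol addition and lactonisation to a butenolide outrun C-acylation. Alternatively, the two anionic partners may fail to react before the electron-rich enolate is degraded by traces of oxygen.
- Fallback with known chemistry: the central ring is bought as a quinone and the indoles are attached to it. It sets out from 1 and comes back to the route at 11.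
- Compound 1 adds through C3 to a free ring position of 2,5-dichloro-1,4-benzoquinone under acid catalysis (HCl, THF), the adduct being re-oxidised in the flask by excess quinone. This gives 3-(5-benzyloxyindol-3-yl)-2,5-dichloro-1,4-benzoquinone F1.
- A second equivalent of 1 is added to the last free position in the same way, with DDQ (2,3-dichloro-5,6-dicyano-1,4-benzoquinone) as oxidant. This gives 2,5-bis(5-benzyloxyindol-3-yl)-3,6-dichloro-1,4-benzoquinone F2.
- The two vinylogous acid chlorides of F2 are exchanged for hydroxide by addition–elimination (NaOH aq, MeOH, reflux, then acid), which gives 11.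

Step 6.
- What may go wrong: the very electron-rich tetrol may be re-oxidised by adventitious air while four hindered oxygens are being capped, leaving partly methylated quinones. Forcing the alkylation may start to methylate the indole nitrogens.
- Fallback: the oxygens are capped at two oxidation levels, so that the tetrol is never formed. It sets out from 11 and comes back to the route at 13.
- The two acidic enol oxygens of 11 are methylated at the stable quinone stage (Me2SO4, K2CO3, acetone). This gives 2,5-bis(5-benzyloxyindol-3-yl)-3,6-dimethoxy-1,4-benzoquinone F3, which can be purified by chromatography.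
- Dithionite reduction (Na2S2O4, EtOAc/H2O) gives the far less air-sensitive 2,5-bis(5-benzyloxyindol-3-yl)-3,6-dimethoxybenzene-1,4-diol F4.
- The two remaining phenols of F4 are methylated (Me2SO4, K2CO3, acetone, reflux, Ar) to give 13.

Step 8.
- What may go wrong: over-methylation to the bis-methyl ether and low conversion per pass. Two equivalent phenols cannot be told apart, so the mono-ether is limited by statistics and material is lost on each recycle.
- Fallback: a non-statistical assembly in which the two different indoles are introduced one after the other. It sets out from 1 and comes back to the route at 15.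
- Compound 1 is coupled once with 2,5-dichloro-1,4-benzoquinone as described above, giving 3-(5-benzyloxyindol-3-yl)-2,5-dichloro-1,4-benzoquinone F1.
- Commercial 5-methoxyindole is then added to the last free ring position (HCl, THF, then DDQ). This gives 2-(5-benzyloxyindol-3-yl)-3,6-dichloro-5-(5-methoxyindol-3-yl)-1,4-benzoquinone F5.
- Hydrolysis (NaOH aq, MeOH, reflux, then acid) gives 2-(5-benzyloxyindol-3-yl)-3,6-dihydroxy-5-(5-methoxyindol-3-yl)-1,4-benzoquinone F6.
- Dithionite reduction gives 3-(5-benzyloxyindol-3-yl)-6-(5-methoxyindol-3-yl)benzene-1,2,4,5-tetrol F7, which is methylated as in step 6 to 5-benzyloxy-3-[2,3,5,6-tetramethoxy-4-(5-methoxyindol-3-yl)phenyl]indole F8.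
- Hydrogenolysis of the single benzyl ether of F8 (H2, Pd/C) gives 15 with no statistical step.

**Further compounds**

F1 | step 5 | 3-(5-benzyloxyindol-3-yl)-2,5-dichloro-1,4-benzoquinone | O=C1C=C(Cl)C(=O)C(c2c[nH]c3ccc(OCc4ccccc4)cc23)=C1Cl
F2 | step 5 | 2,5-bis(5-benzyloxyindol-3-yl)-3,6-dichloro-1,4-benzoquinone | O=C1C(Cl)=C(c2c[nH]c3ccc(OCc4ccccc4)cc23)C(=O)C(Cl)=C1c1c[nH]c2ccc(OCc3ccccc3)cc12
F3 | step 6 | 2,5-bis(5-benzyloxyindol-3-yl)-3,6-dimethoxy-1,4-benzoquinone | COC1=C(c2c[nH]c3ccc(OCc4ccccc4)cc23)C(=O)C(OC)=C(c2c[nH]c3ccc(OCc4ccccc4)cc23)C1=O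
F4 | step 6 | 2,5-bis(5-benzyloxyindol-3-yl)-3,6-dimethoxybenzene-1,4-diol | COc1c(O)c(-c2c[nH]c3ccc(OCc4ccccc4)cc23)c(OC)c(O)c1-c1c[nH]c2ccc(OCc3ccccc3)cc12
F5 | step 8 | 2-(5-benzyloxyindol-3-yl)-3,6-dichloro-5-(5-methoxyindol-3-yl)-1,4-benzoquinone | O=C1C(c2c[nH]c3ccc(OC)cc23)=C(Cl)C(=O)C(c2c[nH]c3ccc(OCc4ccccc4)cc23)=C1Cl
F6 | step 8 | 2-(5-benzyloxyindol-3-yl)-3,6-dihydroxy-5-(5-methoxyindol-3-yl)-1,4-benzoquinone | O=C1C(O)=C(c2c[nH]c3ccc(OCc4ccccc4)cc23)C(=O)C(O)=C1c1c[nH]c2ccc(OC)cc12
F7 | step 8 | 3-(5-benzyloxyindol-3-yl)-6-(5-methoxyindol-3-yl)benzene-1,2,4,5-tetrol | Oc1c(O)c(-c2c[nH]c3ccc(OCc4ccccc4)cc23)c(O)c(O)c1-c1c[nH]c2ccc(OC)cc12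
F8 | step 8 | 5-benzyloxy-3-[2,3,5,6-tetramethoxy-4-(5-methoxyindol-3-yl)phenyl]indole | COc1ccc2[nH]cc(-c3c(OC)c(OC)c(-c4c[nH]c5ccc(OCc6ccccc6)cc45)c(OC)c3OC)c2c1
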